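Everything rests on disconnecting the aryl–oxygen bond O1–C8a of the 1,4-dioxane ring. Ring carbon C4a, which carries O4, is flanked by two oxygenated carbons (C8a and C5), so a symmetric 2,6-dibromophenyl ether provides both: a Pd-catalysed intramolecular etherification joins the benzylic C2 oxygen to one C–Br carbon and closes the dioxane ring with C2 and C3 untouched, and the surviving bromide becomes the C5 phenol. The precursor is the syn-(1S,2S) 2-(2,6-dibromoaryloxy)-1-(3,4,5-trimethoxyphenyl)propane-1,3-diol from an Evans glycolate aldol, with the benzylic hydroxyl free and both primary hydroxyls masked as TIPS ethers.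

Key step: step 7

Remark: the benzodioxane numbering used throughout is O1, C2 (aryl), C3 (CH2OH), O4, C4a, C5 (OH), C6, C7 (propenal), C8, C8a; the target is the (2S,3S)-trans isomer.
Remark: TIPS is chosen over smaller silyl groups because the primary oxygen of the precursor could also close a six-membered ring onto the arene if a silyl group migrated to the benzylic alkoxide under the basic coupling conditions.

Step 1
Reactants: 1 methyl 3,5-dibromo-4-hydroxybenzoate; 2 tert-butyl bromoacetate
Product: 3 tert-butyl 2-[2,6-dibromo-4-(methoxycarbonyl)phenoxy]acetate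
Conditions: K2CO3, DMF, 50 °C
Reagents that add atoms: tert-butyl bromoacetate (2), CC(C)(C)OC(=O)CBr
Why: Williamson etherification, in which the acidic dibromophenol is fully ionised by carbonate and its phenoxide displaces bromide from the activated α-bromo ester by SN2 while the methyl ester is inert under anhydrous conditions.

Step 2
Reactants: 3 tert-butyl 2-[2,6-dibromo-4-(methoxycarbonyl)phenoxy]acetate
Product: 4 2-[2,6-dibromo-4-(methoxycarbonyl)phenoxy]acetic acid
Conditions: TFA, CH2Cl2, rt
Reagents that add atoms: none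
Why: Acidolysis of the tert-butyl ester through the tert-butyl cation releases isobutene and should leave the methyl ester, the aryl ether and the bromides untouched.

Step 3
Reactants: 4 2-[2,6-dibromo-4-(methoxycarbonyl)phenoxy]acetic acid; 5 (R)-4-benzyl-2-oxazolidinone
Product: 7 (R)-4-benzyl-3-{2-[2,6-dibromo-4-(methoxycarbonyl)phenoxy]acetyl}oxazolidin-2-one, via mixed pivalic anhydride 6 (not isolated)
Conditions: PivCl, Et3N, THF, −20 → 0 °C; then 5, LiCl, rt
Reagents that add atoms: (R)-4-benzyl-2-oxazolidinone (5), O=C1N[C@H](Cc2ccccc2)CO1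
Why: Mixed-anhydride N-acylation, in which the LiCl/Et3N-activated oxazolidinone attacks the unhindered aryloxyacetyl carbonyl of the pivalic anhydride in preference to the tert-butyl-shielded one.

Step 4
Reactants: 7 (R)-4-benzyl-3-{2-[2,6-dibromo-4-(methoxycarbonyl)phenoxy]acetyl}oxazolidin-2-one; 8 3,4,5-trimethoxybenzaldehyde
Product: 11 (R)-4-benzyl-3-[(2R,3S)-2-(2,6-dibromo-4-methoxycarbonylphenoxy)-3-hydroxy-3-(3,4,5-trimethoxyphenyl)propanoyl]oxazolidin-2-one, via Z-boron enolate 9 (not isolated), via boron aldolate 10 (not isolated)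
Conditions: Bu2BOTf, Et3N, CH2Cl2, −78 → 0 °C; 8, −78 → 0 °C; then pH 7 buffer, MeOH, 30% H2O2, 0 °C
Reagents that add atoms: 3,4,5-trimethoxybenzaldehyde (8), COc1cc(C=O)cc(OC)c1OC
Why: Evans syn-glycolate aldol, in which the Z dibutylboron enolate reacts through a closed Zimmerman–Traxler chair (syn relationship) and the aldehyde adds to the enolate face opposite the benzyl group of the dipole-opposed (R)-auxiliary, setting both stereocentres as (2R,3S), the centres that become C3 and C2 of the benzodioxane.

Step 5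
Reactants: 11 (R)-4-benzyl-3-[(2R,3S)-2-(2,6-dibromo-4-methoxycarbonylphenoxy)-3-hydroxy-3-(3,4,5-trimethoxyphenyl)propanoyl]oxazolidin-2-one
Product: 12 (1S,2S)-2-[2,6-dibromo-4-(hydroxymethyl)phenoxy]-1-(3,4,5-trimethoxyphenyl)propane-1,3-diol
Conditions: LiBH4, MeOH, THF, 0 → 40 °C
Reagents that add atoms: none
Why: Hydride reduction, in which LiBH4 cleaves the imide at its exocyclic carbonyl at 0 °C and, activated by methanol, reduces the aryl methyl ester on warming, with aryl bromides and both stereocentres unaffected (the C2 descriptor changes from R to S through CIP priorities only).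

Step 6
Reactants: 12 (1S,2S)-2-[2,6-dibromo-4-(hydroxymethyl)phenoxy]-1-(3,4,5-trimethoxyphenyl)propane-1,3-diol
Product: 13 (1S,2S)-2-{2,6-dibromo-4-[(triisopropylsilyloxy)methyl]phenoxy}-1-(3,4,5-trimethoxyphenyl)-3-(triisopropylsilyloxy)propan-1-ol
Conditions: TIPSCl, imidazole, DMF, 0 °C → rt
Reagents that add atoms: triisopropylsilyl chloride (TIPSCl), CC(C)[Si](Cl)(C(C)C)C(C)C
Why: Sterically controlled silylation, in which the bulky TIPS chloride should react only at the two unhindered primary hydroxyls and leave the congested benzylic secondary hydroxyl free.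

Step 7
Reactants: 13 (1S,2S)-2-{2,6-dibromo-4-[(triisopropylsilyloxy)methyl]phenoxy}-1-(3,4,5-trimethoxyphenyl)-3-(triisopropylsilyloxy)propan-1-ol
Product: 14 (2S,3S)-5-bromo-2-(3,4,5-trimethoxyphenyl)-3,7-bis[(triisopropylsilyloxy)methyl]-2,3-dihydro-1,4-benzodioxine
Conditions: Pd(OAc)2 (5 mol %), 2-(di-tert-butylphosphino)-1,1'-binaphthyl (6 mol %), Cs2CO3, toluene, 70 °C
Reagents that add atoms: none
Why: Pd(0) inserts into one of the two equivalent C–Br bonds ortho to the ether oxygen, the carbonate-generated benzylic alkoxide binds palladium, and C–O reductive elimination from the seven-membered oxa-palladacycle forms C8a–O1. The closest known reaction type is the Buchwald–Hartwig intramolecular etherification of o-haloaryl ethers carrying a secondary alcohol, which gives 2-substituted 1,4-benzodioxanes. The six-membered dioxane ring is closed by intramolecular O-arylation at the sp2 carbon, formally a 6-exo attack of oxygen on the arene. No stereocentre is created: the bond forms at the arene carbon and the C2–O bond is never broken, so the syn aldol relationship should become the (2S,3S)-trans ring with retention. The step needs chemoselectivity for the benzylic oxygen over the primary one, which could also close a six-membered ring, and the non-migrating TIPS cap secures this; no regiochemical choice arises because the two bromides are equivalent. The bulky electron-rich phosphine should make reductive elimination faster than β-hydride elimination of the benzylic alkoxide.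

Step 8
Reactants: 14 (2S,3S)-5-bromo-2-(3,4,5-trimethoxyphenyl)-3,7-bis[(triisopropylsilyloxy)methyl]-2,3-dihydro-1,4-benzodioxine
Product: 16 (2S,3S)-2-(3,4,5-trimethoxyphenyl)-3,7-bis[(triisopropylsilyloxy)methyl]-2,3-dihydro-1,4-benzodioxin-5-ol, via aryl pinacol boronate 15 (not isolated)
Conditions: B2pin2, Pd(dppf)Cl2, KOAc, dioxane, 90 °C; then THF, aq. NaOH, 30% H2O2, 0 °C
Reagents that add atoms: hydrogen peroxide, OO
Why: Miyaura borylation of the remaining C5–Br bond followed by hydroperoxide-induced 1,2-aryl migration from boron to oxygen should give the phenol with silyl ethers, the dioxane ring and both stereocentres intact.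

Step 9
Reactants: 16 (2S,3S)-2-(3,4,5-trimethoxyphenyl)-3,7-bis[(triisopropylsilyloxy)methyl]-2,3-dihydro-1,4-benzodioxin-5-ol
Product: 17 (2S,3S)-3,7-bis(hydroxymethyl)-2-(3,4,5-trimethoxyphenyl)-2,3-dihydro-1,4-benzodioxin-5-ol
Conditions: TBAF, THF, 0 °C → rt
Reagents that add atoms: none
Why: Fluoride-induced desilylation, driven by Si–F bond formation, should remove both primary TIPS ethers without touching the dioxane ring or the stereocentres.

Step 10
Reactants: 17 (2S,3S)-3,7-bis(hydroxymethyl)-2-(3,4,5-trimethoxyphenyl)-2,3-dihydro-1,4-benzodioxin-5-ol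
Product: 18 (2S,3S)-5-hydroxy-3-(hydroxymethyl)-2-(3,4,5-trimethoxyphenyl)-2,3-dihydro-1,4-benzodioxine-7-carbaldehyde
Conditions: activated MnO2, acetone, rt
Reagents that add atoms: none
Why: MnO2 oxidation is selective for benzylic alcohols, so only the C7 hydroxymethyl group should be oxidised and the unactivated aliphatic primary alcohol on C3 should remain.

Step 11
Reactants: 18 (2S,3S)-5-hydroxy-3-(hydroxymethyl)-2-(3,4,5-trimethoxyphenyl)-2,3-dihydro-1,4-benzodioxine-7-carbaldehyde; 19 (triphenylphosphoranylidene)acetaldehyde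
Product: 20 (E)-3-[(2S,3S)-5-hydroxy-3-(hydroxymethyl)-2-(3,4,5-trimethoxyphenyl)-2,3-dihydro-1,4-benzodioxin-7-yl]prop-2-enal
Conditions: 19, toluene/THF, 80 °C
Reagents that add atoms: (triphenylphosphoranylidene)acetaldehyde (19), O=CC=P(c1ccccc1)(c1ccccc1)c1ccccc1
Why: Wittig olefination with the stabilised formylmethylene ylide should give the E enal through the thermodynamically favoured oxaphosphetane, the ylide being too weakly basic to be quenched by the phenol or the alcohol.

Compound list
1 | methyl 3,5-dibromo-4-hydroxybenzoate | COC(=O)c1cc(Br)c(O)c(Br)c1 | starting material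
2 | tert-butyl bromoacetate | CC(C)(C)OC(=O)CBr | starting material
3 | tert-butyl 2-[2,6-dibromo-4-(methoxycarbonyl)phenoxy]acetate | COC(=O)c1cc(Br)c(OCC(=O)OC(C)(C)C)c(Br)c1 | intermediate
4 | 2-[2,6-dibromo-4-(methoxycarbonyl)phenoxy]acetic acid | COC(=O)c1cc(Br)c(OCC(=O)O)c(Br)c1 | intermediate
5 | (R)-4-benzyl-2-oxazolidinone | O=C1N[C@H](Cc2ccccc2)CO1 | starting material
6 | mixed pivalic anhydride of acid 4 | COC(=O)c1cc(Br)c(OCC(=O)OC(=O)C(C)(C)C)c(Br)c1 | intermediate (not isolated)
7 | (R)-4-benzyl-3-{2-[2,6-dibromo-4-(methoxycarbonyl)phenoxy]acetyl}oxazolidin-2-one | COC(=O)c1cc(Br)c(OCC(=O)N2[C@H](Cc3ccccc3)COC2=O)c(Br)c1 | intermediate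
8 | 3,4,5-trimethoxybenzaldehyde | COc1cc(C=O)cc(OC)c1OC | starting material
9 | Z dibutylboron enolate of imide 7 | CCCCB(CCCC)O/C(=C\Oc1c(Br)cc(C(=O)OC)cc1Br)N1[C@H](Cc2ccccc2)COC1=O | intermediate (not isolated)
10 | O-dibutylboryl aldolate of 11 | COc1cc([C@H](OB(CCCC)CCCC)[C@H](C(=O)N2[C@H](Cc3ccccc3)COC2=O)Oc2c(Br)cc(C(=O)OC)cc2Br)cc(OC)c1OC | intermediate (not isolated)
11 | (R)-4-benzyl-3-[(2R,3S)-2-(2,6-dibromo-4-methoxycarbonylphenoxy)-3-hydroxy-3-(3,4,5-trimethoxyphenyl)propanoyl]oxazolidin-2-one (syn aldol adduct) | COc1cc([C@H](O)[C@H](C(=O)N2[C@H](Cc3ccccc3)COC2=O)Oc2c(Br)cc(C(=O)OC)cc2Br)cc(OC)c1OC | intermediate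
12 | (1S,2S)-2-[2,6-dibromo-4-(hydroxymethyl)phenoxy]-1-(3,4,5-trimethoxyphenyl)propane-1,3-diol | COc1cc([C@H](O)[C@H](CO)Oc2c(Br)cc(CO)cc2Br)cc(OC)c1OC | intermediate
13 | (1S,2S)-2-{2,6-dibromo-4-[(triisopropylsilyloxy)methyl]phenoxy}-1-(3,4,5-trimethoxyphenyl)-3-(triisopropylsilyloxy)propan-1-ol (key-step precursor) | COc1cc([C@H](O)[C@H](CO[Si](C(C)C)(C(C)C)C(C)C)Oc2c(Br)cc(CO[Si](C(C)C)(C(C)C)C(C)C)cc2Br)cc(OC)c1OC | intermediate
14 | (2S,3S)-5-bromo-2-(3,4,5-trimethoxyphenyl)-3,7-bis[(triisopropylsilyloxy)methyl]-2,3-dihydro-1,4-benzodioxine (key-step product) | COc1cc([C@@H]2Oc3cc(CO[Si](C(C)C)(C(C)C)C(C)C)cc(Br)c3O[C@H]2CO[Si](C(C)C)(C(C)C)C(C)C)cc(OC)c1OC | intermediate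
15 | C5 pinacol boronate of 14 | COc1cc([C@@H]2Oc3cc(CO[Si](C(C)C)(C(C)C)C(C)C)cc(B4OC(C)(C)C(C)(C)O4)c3O[C@H]2CO[Si](C(C)C)(C(C)C)C(C)C)cc(OC)c1OC | intermediate (not isolated)
16 | (2S,3S)-2-(3,4,5-trimethoxyphenyl)-3,7-bis[(triisopropylsilyloxy)methyl]-2,3-dihydro-1,4-benzodioxin-5-ol | COc1cc([C@@H]2Oc3cc(CO[Si](C(C)C)(C(C)C)C(C)C)cc(O)c3O[C@H]2CO[Si](C(C)C)(C(C)C)C(C)C)cc(OC)c1OC | intermediate
17 | (2S,3S)-3,7-bis(hydroxymethyl)-2-(3,4,5-trimethoxyphenyl)-2,3-dihydro-1,4-benzodioxin-5-ol | COc1cc([C@@H]2Oc3cc(CO)cc(O)c3O[C@H]2CO)cc(OC)c1OC | intermediate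
18 | (2S,3S)-5-hydroxy-3-(hydroxymethyl)-2-(3,4,5-trimethoxyphenyl)-2,3-dihydro-1,4-benzodioxine-7-carbaldehyde | COc1cc([C@@H]2Oc3cc(C=O)cc(O)c3O[C@H]2CO)cc(OC)c1OC | intermediate
19 | (triphenylphosphoranylidene)acetaldehyde | O=CC=P(c1ccccc1)(c1ccccc1)c1ccccc1 | starting material
20 | (E)-3-[(2S,3S)-5-hydroxy-3-(hydroxymethyl)-2-(3,4,5-trimethoxyphenyl)-2,3-dihydro-1,4-benzodioxin-7-yl]prop-2-enal | COc1cc([C@@H]2Oc3cc(/C=C/C=O)cc(O)c3O[C@H]2CO)cc(OC)c1OC | target

Total step count: 11. Longest linear sequence: 11 steps (1 → 20).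

Steps most likely to fail

Step 7. The Pd(II) benzylic alkoxide may undergo β-hydride elimination (ketone formation with hydrodebromination, or epimerisation at C2 by reversible hydride return), or reductive elimination may be too slow at the hindered, electron-rich arene. Fallback: setting out from 13, the carbinol would be deprotonated and one of the two equivalent bromides exchanged with n-BuLi (2.1 equiv, THF, −78 °C). The aryllithium would be trapped with B(OMe)3 to give the dimethyl arylboronate F1, which would be oxidised in the same pot (H2O2, aq. NaOH) to the bromophenol F2. Equilibrating acid catalysis (cat. CSA or BF3·OEt2, CH2Cl2, low temperature) would then ionise the electron-rich benzylic carbinol so that the new phenol oxygen closes the ring at C2. The fixed C3 centre should steer this reversible closure to the diequatorial trans ring, and the route is rejoined at 14.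

Step 11. The weakly nucleophilic formyl ylide may olefinate sluggishly, and the product enal may be homologated further to the dienal. Fallback: setting out from 18, Wittig olefination with the more nucleophilic ester ylide Ph3P=CHCO2Et (toluene, 60 °C) would give the ethyl (E)-cinnamate F3. Excess DIBAL-H (THF, −78 °C) would reduce it to the cinnamyl alcohol F4, and MnO2 (acetone, rt) would oxidise only the allylic alcohol, returning to the route at the target 20.

Step 8. Borylation next to the ring oxygen may stall or give protodebromination, and the electron-rich phenol may be over-oxidised during the peroxide stage. Fallback: setting out from 14, direct Pd-catalysed hydroxylation of the bromide (Pd2(dba)3, tBuXPhos, KOH, dioxane/H2O, 100 °C), a C–O coupling that avoids the boronate and the peroxide altogether, would give the phenol and rejoin the route at 16; no new compound arises.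

Further compounds
F1 | step 7 | dimethyl {3-bromo-2-[(1S,2S)-1-hydroxy-1-(3,4,5-trimethoxyphenyl)-3-(triisopropylsilyloxy)propan-2-yl]oxy-5-[(triisopropylsilyloxy)methyl]phenyl}boronate | COc1cc([C@H](O)[C@H](CO[Si](C(C)C)(C(C)C)C(C)C)Oc2c(Br)cc(CO[Si](C(C)C)(C(C)C)C(C)C)cc2B(OC)OC)cc(OC)c1OC
F2 | step 7 | (1S,2S)-2-{2-bromo-6-hydroxy-4-[(triisopropylsilyloxy)methyl]phenoxy}-1-(3,4,5-trimethoxyphenyl)-3-(triisopropylsilyloxy)propan-1-ol | COc1cc([C@H](O)[C@H](CO[Si](C(C)C)(C(C)C)C(C)C)Oc2c(Br)cc(CO[Si](C(C)C)(C(C)C)C(C)C)cc2O)cc(OC)c1OC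
F3 | step 11 | ethyl (E)-3-[(2S,3S)-5-hydroxy-3-(hydroxymethyl)-2-(3,4,5-trimethoxyphenyl)-2,3-dihydro-1,4-benzodioxin-7-yl]prop-2-enoate | COc1cc([C@@H]2Oc3cc(/C=C/C(=O)OCC)cc(O)c3O[C@H]2CO)cc(OC)c1OC
F4 | step 11 | (2S,3S)-3-(hydroxymethyl)-7-[(E)-3-hydroxyprop-1-enyl]-2-(3,4,5-trimethoxyphenyl)-2,3-dihydro-1,4-benzodioxin-5-ol | COc1cc([C@@H]2Oc3cc(/C=C/CO)cc(O)c3O[C@H]2CO)cc(OC)c1OC
F0 | step 8 | none | none
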